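## The problem

The target is a 3-deoxy B-type proanthocyanidin in which C4 of a (2S,4R)-luteoliflavan unit is bonded to C8 of (−)-epigallocatechin 3-O-gallate. The lower half can be assembled from commercial (−)-epigallocatechin 6, which brings the (2R,3R) stereocenters, and a gallic acid derivative, so the synthesis has to build ring C of the upper flavan and the bond from upper C4 to lower C8, a diarylmethine carbon between two 2,6-dioxygenated benzene rings that must be joined at C8 and not at C6 of lower ring A. The upper unit has two stereocenters in a 1,3-trans relation on ring C and no oxygen at C3 to direct either; the stereocenters of the lower unit are too remote to fix its absolute configuration, so C2 must be set by a catalyst. C2 can then control C4 through the ring, but only if the C4–aryl bond is formed last, since hydrogenation of any ring C alkene would deliver the 2,4-cis isomer. Sensitive features are the twelve phenols (the two pyrogallol-type rings are air-sensitive in base), the galloyl ester, and lower C2, which epimerizes in base through a quinone methide while the 4'-hydroxyl is free. Under acid the interflavan bond and the cyclic benzylic ethers are labile, and a 3-deoxyflavan-4-yl cation easily loses a proton to a flav-3-ene that oligomerizes. The feature that opens the key step is that upper C4 carries two aryl carbons (C4a of upper ring A and C8 of lower ring A) and one hydrogen and is joined through C3H2 to the benzylic ether carbon C2, while upper ring A is a phloroglucinol whose two carbons ortho to O1 are equivalent. The atoms O1–C2–C3–C4 are therefore those of an aryl propargyl ether, Ar–O–CH(Ar)–C≡CH, whose terminal alkyne carbon has the oxidation level of C4 and can be arylated twice, first by its own ring A and then by C8 of the lower unit.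

## Retrosynthesis

13 from 12: the twelve O–CH2Ph bonds are cut. Benzyl ethers are chosen over silyl ethers or esters because their removal is neutral, which the ester, the interflavan bond and the pyrogallol rings all tolerate. The forward step has to leave the benzylic C–O and C–C bonds of both flavan rings intact.

12 from 5 and 9: two bonds at upper C4 are cut, C4–C8 (lower) and C4–C4a, which unravels ring C to the alkyne of aryl propargyl ether 5. Cutting only C4–C8 would leave a preformed chiral flavan with a leaving group at C4 that must be made and resolved separately. The double cut removes ring C, the C4 stereocenter and the interflavan bond at once and leaves an acyclic ether with a single stereocenter. Forward, the alkyne terminus must be attacked first by ring A of 5 (closing ring C to flav-3-ene 10) and then, after protonation to cation 11, by C8 of 9. This asks for 6-endo closure, an untouched C2, C8 selectivity and trans capture.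

5 from 3 and 4: the O1–C2 bond is cut. A copper allenylidene formed from racemic propargylic acetate 3 is planar, so both enantiomers converge and phenol 4 adds under control of a chiral ligand. This is preferred to an SN2 displacement on a resolved alcohol, which is prone to ionization at this electron-rich benzylic carbon. Forward, O-attack must beat C-attack.

3 from 1: the C2–C3 bond and the acetyl C–O bond are cut. Acetylide addition to aldehyde 1 gives alkoxide 2, which is acetylated in the same flask. The racemate is acceptable by design.

9 from 7 and 8: the ester bond between O3 and the galloyl carbonyl is cut. Bringing the galloyl group in as the commercial tribenzyl ether 8 means that the ester never meets the basic alkylation medium and that the flavan carries only five phenols when it does. Forward, the hindered axial 3-hydroxyl of 7 must be acylated without disturbing C2.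

7 from 6: the five phenolic O–benzyl bonds are cut. Forward, the phenols must be capped without alkylating the secondary 3-hydroxyl and without epimerizing C2.

## Roads not taken

Alternative 1: the obvious cut, C4–C8 only.
- Forward: racemic flavanone A1 is reduced with RuCl(p-cymene)[(S,S)-TsDPEN] under kinetic resolution to cis-flavan-4-ol A2, which a Lewis acid ionizes for capture by 9 to give 12.
- Why not: this passes through the same cation as the chosen plan, so it gains nothing in control of C4. Ring C must be built first as a racemate and then resolved, and a kinetic resolution uses at most half of A1. Reaching A2 takes more operations than the two that lead to 5, and ring closure and fragment union remain separate steps.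

Alternative 2: cut C4–C8 and add a temporary hydroxyl at upper C3.
- Forward: benzylated epicatechin A3 is oxidized at C4 (DDQ, 2-ethoxyethanol) to ether A4. Lewis acid coupling with 9 gives dimer A5, where the axial 3-hydroxyl enforces 3,4-trans attack. Barton–McCombie deoxygenation then gives 12.
- Why not: stereocontrol here is the most secure of all, and the 3-oxygen also suppresses the flav-3-ene pathway. The chosen plan wins on step and redox economy. This road needs about eight operations against six and introduces a C4 oxidation and a C3 oxygen only to remove them, the latter from a hindered axial alcohol next to the diarylmethine.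

Alternative 3: cut C4–C8 at the flavylium oxidation level.
- Forward: unprotected (−)-epigallocatechin 3-O-gallate A6 adds through C8 to C4 of luteolinidin chloride A7 in weak acid to give flav-2-ene A8, and the enol ether C2=C3 is hydrogenated.
- Why not: it is the shortest on paper and needs no protecting groups, but it fails at both upper stereocenters. C4 of A8 forms under the influence of remote stereocenters only, so both epimers are expected. Hydrogen then reaches C2 from the face away from the 4-aryl group, which gives the 2,4-cis flavan. Acid equilibration to correct this would cleave the interflavan bond.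

Key step: step 5

Assumption: the (R,R)-configured pybox ligand is taken to deliver the (S)-ether 5; the sense of induction depends on ligand and substrate, and the enantiomeric ligand is used if the opposite sense is found.

## Route

Step 1  
Reactants: 1 3,4-bis(benzyloxy)benzaldehyde  
Product: 3 rac-1-[3,4-bis(benzyloxy)phenyl]prop-2-yn-1-yl acetate, via bromomagnesium alkoxide 2 (not isolated)  
Conditions: HC≡CMgBr (1.2 equiv), THF, 0 °C; then Ac2O (1.5 equiv), 0 °C to rt  
Reagents that add atoms: ethynylmagnesium bromide, C#C[Mg]Br; acetic anhydride, CC(=O)OC(C)=O  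
Why: Grignard addition of the acetylide to the aldehyde, then acylation of the magnesium alkoxide in the same flask. The carbinol center is formed as a racemate on purpose, since step 2 is enantioconvergent.

Step 2  
Reactants: 3 rac-1-[3,4-bis(benzyloxy)phenyl]prop-2-yn-1-yl acetate; 4 3,5-bis(benzyloxy)phenol  
Product: 5 1,3-bis(benzyloxy)-5-({(1S)-1-[3,4-bis(benzyloxy)phenyl]prop-2-yn-1-yl}oxy)benzene  
Conditions: (CuOTf)2·C6H6 (2.5 mol %), (R,R)-Ph-pybox [2,6-bis((4R)-4-phenyl-4,5-dihydrooxazol-2-yl)pyridine] (6 mol %), iPr2NEt (1.2 equiv), CH2Cl2, −20 °C  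
Reagents that add atoms: none  
Why: Copper-catalysed asymmetric propargylic substitution. The copper acetylide of 3 loses acetate to a copper allenylidene, so both enantiomers of 3 pass through one planar intermediate, and the phenoxide of 4 adds through oxygen to the gamma carbon inside the chiral pybox pocket, setting the (S) center that becomes upper C2. The terminal alkyne this mechanism requires is the one consumed in step 5.

Step 3  
Reactants: 6 (−)-epigallocatechin  
Product: 7 (2R,3R)-5,7-bis(benzyloxy)-2-[3,4,5-tris(benzyloxy)phenyl]chroman-3-ol  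
Conditions: BnBr (5.5 equiv), K2CO3 (6 equiv), degassed DMF, argon, −10 °C to rt  
Reagents that add atoms: benzyl bromide, BrCc1ccccc1  
Why: Williamson etherification of the five phenols; carbonate does not deprotonate the secondary 3-hydroxyl, which stays free. The 4'-hydroxyl of the pyrogallol ring is the most acidic and is capped first, which closes the quinone methide path to epimerization at C2. No stereocenter is formed.

Step 4  
Reactants: 7 (2R,3R)-5,7-bis(benzyloxy)-2-[3,4,5-tris(benzyloxy)phenyl]chroman-3-ol; 8 3,4,5-tris(benzyloxy)benzoic acid  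
Product: 9 (2R,3R)-5,7-bis(benzyloxy)-2-[3,4,5-tris(benzyloxy)phenyl]chroman-3-yl 3,4,5-tris(benzyloxy)benzoate  
Conditions: DCC (1.5 equiv), DMAP (0.3 equiv), CH2Cl2, 0 °C to rt  
Reagents that add atoms: none  
Why: Steglich esterification: the O-acylisourea of 8 is passed on by DMAP as an acylpyridinium ion, which acylates the hindered axial 3-hydroxyl under neutral conditions. The C3–O bond is not broken and C2 is not exposed to base, so both stereocenters are retained.

Step 5  
Reactants: 5 1,3-bis(benzyloxy)-5-({(1S)-1-[3,4-bis(benzyloxy)phenyl]prop-2-yn-1-yl}oxy)benzene; 9 (2R,3R)-5,7-bis(benzyloxy)-2-[3,4,5-tris(benzyloxy)phenyl]chroman-3-yl 3,4,5-tris(benzyloxy)benzoate  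
Product: 12 (2R,3R)-5,7-bis(benzyloxy)-8-{(2S,4R)-5,7-bis(benzyloxy)-2-[3,4-bis(benzyloxy)phenyl]chroman-4-yl}-2-[3,4,5-tris(benzyloxy)phenyl]chroman-3-yl 3,4,5-tris(benzyloxy)benzoate, via flav-3-ene 10 (not isolated), via flavan-4-yl cation 11 (not isolated)  
Conditions: [Au{P(tBu)2(2-biphenylyl)}(NCMe)]SbF6 (2 mol %), CH2Cl2, 0 °C; solution then added over 4 h to 9 (3 equiv), HNTf2 (5 mol %), CH2Cl2, −60 °C; Et3N quench  
Reagents that add atoms: none  
Why: Proposed new method: a relay geminal diarylation of the alkyne terminus by two different arenes, the closest known reaction types being gold-catalysed cycloisomerization of aryl propargyl ethers to 2H-chromenes, twofold hydroarylation of terminal alkynes to 1,1-diarylalkanes, and capture of flavan-4-yl cations by flavan-3-ol nucleophiles. Cationic monovalent gold activates the alkyne of 5 and an ortho carbon of the 3,5-bis(benzyloxy)phenoxy ring attacks its terminus (6-endo-dig closure of ring C; the two ortho carbons are equivalent, so only one chromene can form), and protodeauration gives 10 without touching the C2–O or C2–H bond. In the second flask the acid protonates 10 at C3 to give cation 11, stabilised by O1 and the 5- and 7-benzyloxy groups. C8 of 9 attacks C4 of 11 and rearomatisation returns the proton, so the acid is catalytic and all atoms of 5 and 9 end in 12. The new C4 stereocenter is controlled by C2: in the sofa conformer of 11 with the 2-aryl group pseudo-equatorial the arene enters along the pseudo-axial trajectory on the face that carries H-2, placing the incoming aryl trans to the 2-aryl group (4R), and the peri 5-benzyloxy group disfavours the equatorial approach that would give the cis isomer. The step needs C8 over C6 selectivity in 9 (C6 lies between two benzyloxy groups, C8 next to the ring oxygen), capture of 11 by 9 rather than by a second molecule of 10 (secured by slow inverse addition into excess 9, which keeps 10 dilute), and integrity of C2 (the acid never meets 5 and acts at −60 °C). The excess of 9 is recovered.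

Step 6  
Reactants: 12 (2R,3R)-5,7-bis(benzyloxy)-8-{(2S,4R)-5,7-bis(benzyloxy)-2-[3,4-bis(benzyloxy)phenyl]chroman-4-yl}-2-[3,4,5-tris(benzyloxy)phenyl]chroman-3-yl 3,4,5-tris(benzyloxy)benzoate  
Product: 13 (2R,3R)-8-[(2S,4R)-2-(3,4-dihydroxyphenyl)-5,7-dihydroxychroman-4-yl]-5,7-dihydroxy-2-(3,4,5-trihydroxyphenyl)chroman-3-yl 3,4,5-trihydroxybenzoate  
Conditions: H2 (1 atm), Pd(OH)2/C, THF/MeOH/H2O, rt; filtration under argon, lyophilization  
Reagents that add atoms: none  
Why: Heterogeneous hydrogenolysis of the twelve benzyl aryl ethers under neutral conditions, as is standard for benzylated proanthocyanidin gallates. The ester, the interflavan C–C bond and the ring-held benzylic ethers C2–O1 should be cleaved far more slowly than benzyl aryl ethers, and no stereocenter is touched.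

## Compound list

1 | 3,4-bis(benzyloxy)benzaldehyde | O=Cc1ccc(OCc2ccccc2)c(OCc2ccccc2)c1 | starting material  
2 | bromomagnesium 1-[3,4-bis(benzyloxy)phenyl]prop-2-yn-1-olate (racemic) | C#CC(O[Mg]Br)c1ccc(OCc2ccccc2)c(OCc2ccccc2)c1 | intermediate  
3 | rac-1-[3,4-bis(benzyloxy)phenyl]prop-2-yn-1-yl acetate | C#CC(OC(C)=O)c1ccc(OCc2ccccc2)c(OCc2ccccc2)c1 | intermediate  
4 | 3,5-bis(benzyloxy)phenol | Oc1cc(OCc2ccccc2)cc(OCc2ccccc2)c1 | starting material  
5 | 1,3-bis(benzyloxy)-5-({(1S)-1-[3,4-bis(benzyloxy)phenyl]prop-2-yn-1-yl}oxy)benzene | C#C[C@H](Oc1cc(OCc2ccccc2)cc(OCc2ccccc2)c1)c1ccc(OCc2ccccc2)c(OCc2ccccc2)c1 | intermediate  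
6 | (−)-epigallocatechin | O[C@@H]1Cc2c(O)cc(O)cc2O[C@@H]1c1cc(O)c(O)c(O)c1 | starting material  
7 | (2R,3R)-5,7-bis(benzyloxy)-2-[3,4,5-tris(benzyloxy)phenyl]chroman-3-ol | O[C@@H]1Cc2c(OCc3ccccc3)cc(OCc3ccccc3)cc2O[C@@H]1c1cc(OCc2ccccc2)c(OCc2ccccc2)c(OCc2ccccc2)c1 | intermediate  
8 | 3,4,5-tris(benzyloxy)benzoic acid | OC(=O)c1cc(OCc2ccccc2)c(OCc2ccccc2)c(OCc2ccccc2)c1 | starting material  
9 | (2R,3R)-5,7-bis(benzyloxy)-2-[3,4,5-tris(benzyloxy)phenyl]chroman-3-yl 3,4,5-tris(benzyloxy)benzoate | O=C(O[C@@H]1Cc2c(OCc3ccccc3)cc(OCc3ccccc3)cc2O[C@@H]1c1cc(OCc2ccccc2)c(OCc2ccccc2)c(OCc2ccccc2)c1)c1cc(OCc2ccccc2)c(OCc2ccccc2)c(OCc2ccccc2)c1 | intermediate  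
10 | (2S)-5,7-bis(benzyloxy)-2-[3,4-bis(benzyloxy)phenyl]-2H-chromene | C1=C[C@@H](c2ccc(OCc3ccccc3)c(OCc3ccccc3)c2)Oc2cc(OCc3ccccc3)cc(OCc3ccccc3)c21 | intermediate  
11 | (2S)-5,7-bis(benzyloxy)-2-[3,4-bis(benzyloxy)phenyl]chroman-4-ylium bis(trifluoromethylsulfonyl)amide | [CH+]1C[C@@H](c2ccc(OCc3ccccc3)c(OCc3ccccc3)c2)Oc2cc(OCc3ccccc3)cc(OCc3ccccc3)c21.[N-](S(=O)(=O)C(F)(F)F)S(=O)(=O)C(F)(F)F | intermediate  
12 | (2R,3R)-5,7-bis(benzyloxy)-8-{(2S,4R)-5,7-bis(benzyloxy)-2-[3,4-bis(benzyloxy)phenyl]chroman-4-yl}-2-[3,4,5-tris(benzyloxy)phenyl]chroman-3-yl 3,4,5-tris(benzyloxy)benzoate | O=C(O[C@@H]1Cc2c(OCc3ccccc3)cc(OCc3ccccc3)c([C@@H]3C[C@@H](c4ccc(OCc5ccccc5)c(OCc5ccccc5)c4)Oc4cc(OCc5ccccc5)cc(OCc5ccccc5)c43)c2O[C@@H]1c1cc(OCc2ccccc2)c(OCc2ccccc2)c(OCc2ccccc2)c1)c1cc(OCc2ccccc2)c(OCc2ccccc2)c(OCc2ccccc2)c1 | intermediate  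
13 | (2R,3R)-8-[(2S,4R)-2-(3,4-dihydroxyphenyl)-5,7-dihydroxychroman-4-yl]-5,7-dihydroxy-2-(3,4,5-trihydroxyphenyl)chroman-3-yl 3,4,5-trihydroxybenzoate | O=C(O[C@@H]1Cc2c(O)cc(O)c([C@@H]3C[C@@H](c4ccc(O)c(O)c4)Oc4cc(O)cc(O)c43)c2O[C@@H]1c1cc(O)c(O)c(O)c1)c1cc(O)c(O)c(O)c1 | target  

## Step count and risk

Total step count: 6. Longest linear sequence: 4 steps (steps 1, 2, 5, 6; the branch through steps 3 and 4 is of equal length up to step 5).

Step 5 (key step). The most likely failure is cationic oligomerization. Every cation 11 is born from chromene 10, whose C3 is a stronger nucleophile than C8 of 9, so attack of 10 on 11, or hydride transfer from C2–H of 10 to 11, competes with capture by 9 unless 10 stays dilute. The fallback sets out from 5. The gold cycloisomerization is run as before, and methanol containing pyridinium p-toluenesulfonate is then added to the crude solution of 10. The alcohol, in large excess, adds to the cation and gives (2S)-5,7-bis(benzyloxy)-2-[3,4-bis(benzyloxy)phenyl]-4-methoxychroman F1 as a mixture of C4 epimers. F1 is isolated and ionized with catalytic TMSOTf in CH2Cl2 at −78 °C in the presence of 9, the established way of joining 4-alkoxyflavans to benzylated flavan-3-ols. No alkene is present when the cation forms, and the route is rejoined at 12.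

Step 2. The most likely failure is C-propargylation, an ortho carbon of the electron-rich phenoxide attacking the allenylidene in place of oxygen. A second risk is erosion of enantiomeric purity by re-ionization of the product ether, whose aryloxide is itself a leaving group. The fallback sets out from 3. Alcoholysis with immobilized Candida antarctica lipase B and n-butanol in tert-butyl methyl ether is expected to cleave the (R)-acetate and leave the (S)-enantiomer of 3, giving (R)-1-[3,4-bis(benzyloxy)phenyl]prop-2-yn-1-ol F2. Mitsunobu etherification of F2 with 4 (PPh3, diisopropyl azodicarboxylate, toluene, −20 °C) inverts the center and rejoins the route at 5.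

Step 3. The most likely failure is base-mediated damage before all phenols are capped: epimerization at C2 through the B-ring quinone methide, autoxidation of the pyrogallol phenoxide, or C-benzylation of the phloroglucinol ring. The fallback sets out from 6. Acetylation (Ac2O, pyridine, rt) gives (−)-epigallocatechin hexaacetate F3. Deacetylative benzylation (benzyl bromide, K2CO3, methanol, DMF) then releases each phenoxide slowly, so it is alkylated at once and free phenoxide never accumulates; the secondary 3-acetate is methanolysed in the same medium to the alcohol, which carbonate does not benzylate. The route is rejoined at 7.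

Step 6. The most likely failure is hydrogenolytic opening of the benzylic C2–O1 bonds competing with removal of the last of the twelve benzyl groups, which are slow to leave once the molecule has become polar. The fallback sets out from 12 and removes the benzyl groups without hydrogen or a metal surface: BCl3 with pentamethylbenzene as cation scavenger in CH2Cl2 at −78 °C, then methanol. This leads directly to 13 and makes no new compound.

## Further compounds

F1 | step 5 | (2S)-5,7-bis(benzyloxy)-2-[3,4-bis(benzyloxy)phenyl]-4-methoxychroman (C4 epimers) | COC1C[C@@H](c2ccc(OCc3ccccc3)c(OCc3ccccc3)c2)Oc2cc(OCc3ccccc3)cc(OCc3ccccc3)c21  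
F2 | step 2 | (R)-1-[3,4-bis(benzyloxy)phenyl]prop-2-yn-1-ol | C#C[C@@H](O)c1ccc(OCc2ccccc2)c(OCc2ccccc2)c1  
F3 | step 3 | (−)-epigallocatechin hexaacetate | CC(=O)O[C@@H]1Cc2c(OC(C)=O)cc(OC(C)=O)cc2O[C@@H]1c1cc(OC(C)=O)c(OC(C)=O)c(OC(C)=O)c1  
F0 | step 6 | none | none  
A1 | alternative 1 | racemic 5,7-bis(benzyloxy)-2-[3,4-bis(benzyloxy)phenyl]chroman-4-one | O=C1CC(c2ccc(OCc3ccccc3)c(OCc3ccccc3)c2)Oc2cc(OCc3ccccc3)cc(OCc3ccccc3)c21  
A2 | alternative 1 | (2S,4S)-5,7-bis(benzyloxy)-2-[3,4-bis(benzyloxy)phenyl]chroman-4-ol | O[C@H]1C[C@@H](c2ccc(OCc3ccccc3)c(OCc3ccccc3)c2)Oc2cc(OCc3ccccc3)cc(OCc3ccccc3)c21  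
A3 | alternative 2 | 5,7,3',4'-tetra-O-benzyl-(−)-epicatechin | O[C@@H]1Cc2c(OCc3ccccc3)cc(OCc3ccccc3)cc2O[C@@H]1c1ccc(OCc2ccccc2)c(OCc2ccccc2)c1  
A4 | alternative 2 | 5,7,3',4'-tetra-O-benzyl-4β-(2-ethoxyethoxy)-(−)-epicatechin | CCOCCO[C@@H]1[C@@H](O)[C@@H](c2ccc(OCc3ccccc3)c(OCc3ccccc3)c2)Oc2cc(OCc3ccccc3)cc(OCc3ccccc3)c21  
A5 | alternative 2 | 5,7,3',4'-tetra-O-benzyl-(−)-epicatechin-(4β→8)-octa-O-benzyl-(−)-epigallocatechin 3-O-gallate | O=C(O[C@@H]1Cc2c(OCc3ccccc3)cc(OCc3ccccc3)c([C@@H]3[C@@H](O)[C@@H](c4ccc(OCc5ccccc5)c(OCc5ccccc5)c4)Oc4cc(OCc5ccccc5)cc(OCc5ccccc5)c43)c2O[C@@H]1c1cc(OCc2ccccc2)c(OCc2ccccc2)c(OCc2ccccc2)c1)c1cc(OCc2ccccc2)c(OCc2ccccc2)c(OCc2ccccc2)c1  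
A6 | alternative 3 | (−)-epigallocatechin 3-O-gallate | O=C(O[C@@H]1Cc2c(O)cc(O)cc2O[C@@H]1c1cc(O)c(O)c(O)c1)c1cc(O)c(O)c(O)c1  
A7 | alternative 3 | luteolinidin chloride (5,7-dihydroxy-2-(3,4-dihydroxyphenyl)chromenylium chloride) | Oc1cc(O)c2ccc(-c3ccc(O)c(O)c3)[o+]c2c1.[Cl-]  
A8 | alternative 3 | (2R,3R)-8-[2-(3,4-dihydroxyphenyl)-5,7-dihydroxy-4H-chromen-4-yl]-5,7-dihydroxy-2-(3,4,5-trihydroxyphenyl)chroman-3-yl 3,4,5-trihydroxybenzoate (both C4 epimers) | O=C(O[C@@H]1Cc2c(O)cc(O)c(C3C=C(c4ccc(O)c(O)c4)Oc4cc(O)cc(O)c43)c2O[C@@H]1c1cc(O)c(O)c(O)c1)c1cc(O)c(O)c(O)c1  
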